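The plan cuts ring C of the middle flavan unit at C3–C4 and O1–C2. The feature exploited is that O1, C8a, C4a and C4 form a latent oxadiene fused to ring A. C2–C3, with its aryl and galloyloxy groups cis, is a Z alkene. One acid-catalysed [4+2] addition thus closes ring C, sets C2, C3 and C4, and delivers the gallate. Its precursor is an ortho-hydroxy diarylcarbinol that ties a bromine-capped phloroglucinol ring to C8 of protected epicatechin. Everything else is established chemistry: the bromine only blocks C8, and the top unit comes from epicatechin through a cationic C4–C8 coupling.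

Key step: step 11

**Remarks**
- Flavan numbering is used. The bottom unit carries C4H2, and the middle and top units lie above it.
- Abbreviations: Bn = benzyl. TBS = tert-butyldimethylsilyl. TRIP = 3,3′-bis(2,4,6-triisopropylphenyl)-1,1′-binaphthyl-2,2′-diyl hydrogen phosphate.
- Assumption: the name is read as the 3,3′,3″-tri-O-gallate of epicatechin-(4β→8)-epicatechin-(4β→8)-epicatechin. This is what the SMILES encodes (2,3-cis and 3,4-trans in both upper units).
- The enantiomer of TRIP that leaves the required quinone methide face open is assigned by a test reaction.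
- The two diarylcarbinols are epimer mixtures at the carbinol carbon, and one epimer is drawn.
- The phenol of the ring A aldehyde travels as an allyl ether through the organolithium step, because a free phenol would quench the aryllithium.

**Step 1**
Reactants: 1 (−)-epicatechin
Product: 2 5,7,3′,4′-tetra-O-benzyl-(−)-epicatechin (2R,3R; 3-OH free)
Conditions: BnBr (4.4 equiv), K2CO3, DMF, argon, 0 °C to rt
Reagents that add atoms: benzyl bromide, BrCc1ccccc1
Why: Williamson etherification under carbonate conditions alkylates the four phenols and leaves the secondary C3 alcohol free, and exclusion of air keeps C2 and C3 of 1 unchanged.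

**Step 2**
Reactants: 2 5,7,3′,4′-tetra-O-benzyl-(−)-epicatechin
Product: 3 8-bromo-5,7,3′,4′-tetra-O-benzylepicatechin (2R,3R)
Conditions: NBS (1.0 equiv), CH2Cl2, −45 °C to rt
Reagents that add atoms: N-bromosuccinimide, O=C1CCC(=O)N1Br
Why: Electrophilic aromatic bromination of benzylated flavan-3-ols takes place at C8, the most reactive ring A position between O1 and the 7-benzyloxy group, so one equivalent of NBS should give the 8-bromide, which serves both the bottom and the top unit.

**Step 3**
Reactants: 3 8-bromo-5,7,3′,4′-tetra-O-benzylepicatechin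
Product: 4 8-bromo-3-O-TBS-5,7,3′,4′-tetra-O-benzylepicatechin (2R,3R)
Conditions: TBSCl, imidazole, DMF, rt
Reagents that add atoms: tert-butyldimethylsilyl chloride, CC(C)(C)[Si](C)(C)Cl
Why: Imidazole-promoted silylation masks the only acidic proton before the lithiation of step 9 with a group that survives organolithium, acid-catalysis and radical conditions.

**Step 4**
Reactants: 5 2,4,6-trihydroxybenzaldehyde
Product: 6 2,4-bis(benzyloxy)-6-hydroxybenzaldehyde
Conditions: BnBr (2.05 equiv), K2CO3, DMF, rt
Reagents that add atoms: benzyl bromide, BrCc1ccccc1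
Why: In this selective Williamson etherification the hydroxyl that stays hydrogen-bonded to the formyl group is the least nucleophilic, so two equivalents of benzyl bromide should leave it free.

**Step 5**
Reactants: 6 2,4-bis(benzyloxy)-6-hydroxybenzaldehyde
Product: 7 4,6-bis(benzyloxy)-3-bromo-2-hydroxybenzaldehyde
Conditions: NBS (1.0 equiv), i-Pr2NH (10 mol %), CH2Cl2, 0 °C
Reagents that add atoms: N-bromosuccinimide, O=C1CCC(=O)N1Br
Why: Amine-catalysed ortho-bromination of a phenol delivers bromine next to the free hydroxyl (C3), the site at which 2-hydroxy-4,6-dialkoxyaryl carbonyl compounds are known to be halogenated, and not between the two benzyloxy groups.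

**Step 6**
Reactants: 7 4,6-bis(benzyloxy)-3-bromo-2-hydroxybenzaldehyde
Product: 8 2-(allyloxy)-4,6-bis(benzyloxy)-3-bromobenzaldehyde
Conditions: allyl bromide, K2CO3, DMF, 50 °C
Reagents that add atoms: allyl bromide, C=CCBr
Why: Williamson etherification removes the phenolic proton and restores full aldehyde reactivity, and the allyl group is chosen because it later leaves under non-acidic palladium catalysis.

**Step 7**
Reactants: 9 3,4-bis(benzyloxy)benzaldehyde
Product: 10 1,2-bis(benzyloxy)-4-ethynylbenzene
Conditions: dimethyl (1-diazo-2-oxopropyl)phosphonate, K2CO3, MeOH/THF, rt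
Reagents that add atoms: dimethyl (1-diazo-2-oxopropyl)phosphonate, CC(=O)C(=[N+]=[N-])P(=O)(OC)OC
Why: The Seyferth–Gilbert homologation in its Ohira–Bestmann form turns a non-enolisable aromatic aldehyde into the terminal alkyne in one operation under mild base.

**Step 8**
Reactants: 10 1,2-bis(benzyloxy)-4-ethynylbenzene; 11 3,4,5-tris(benzyloxy)benzoic acid
Product: 12 (Z)-2-[3,4-bis(benzyloxy)phenyl]vinyl 3,4,5-tris(benzyloxy)benzoate
Conditions: Ru(methallyl)2(dppb) (2 mol %), toluene, 50 °C
Reagents that add atoms: none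
Why: Ruthenium-catalysed anti-Markovnikov addition of a carboxylic acid to a terminal arylalkyne runs through a vinylidene complex whose α-carbon takes up the carboxylate, and protonolysis of the alkenyl–ruthenium bond leaves oxygen and aryl group cis, which is the known Z outcome for benzoic acids and arylacetylenes.

**Step 9**
Reactants: 4 8-bromo-3-O-TBS-5,7,3′,4′-tetra-O-benzylepicatechin; 8 2-(allyloxy)-4,6-bis(benzyloxy)-3-bromobenzaldehyde
Product: 14 allyl-protected diarylcarbinol joining C1 of the bromo ring to C8 of the bottom unit (both carbinol epimers), via 8-lithio flavan 13 (not isolated)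
Conditions: n-BuLi (0.98 equiv), THF, −78 °C; then 8, −78 °C; water quench, Et3N-deactivated silica
Reagents that add atoms: none
Why: Bromine–lithium exchange followed by 1,2-addition of the aryllithium to the aldehyde is far faster at −78 °C than aryl–aryl bromine–lithium scrambling, di-ortho-alkoxyaryllithiums are known to add even to more hindered carbonyl groups, and the new carbinol centre needs no control because step 11 erases it.

**Step 10**
Reactants: 14 allyl-protected diarylcarbinol
Product: 15 ortho-hydroxy diarylcarbinol: [4,6-bis(benzyloxy)-3-bromo-2-hydroxyphenyl][3-O-TBS-5,7,3′,4′-tetra-O-benzylepicatechin-8-yl]methanol (both carbinol epimers)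
Conditions: Pd(PPh3)4 (5 mol %), morpholine, THF, rt
Reagents that add atoms: none
Why: In this Tsuji–Trost deallylation zerovalent palladium ionises the aryl allyl ether and morpholine traps the π-allyl fragment, the basic medium spares the acid-labile carbinol, and the hindered electron-rich C–Br bond should not undergo oxidative addition at rt.

**Step 11**
Reactants: 15 ortho-hydroxy diarylcarbinol; 12 (Z)-2-[3,4-bis(benzyloxy)phenyl]vinyl 3,4,5-tris(benzyloxy)benzoate
Product: 17 benzyl-protected 8-bromoepicatechin 3-O-gallate-(4β→8)-3-O-TBS-epicatechin, via ortho-quinone methide 16 (not isolated)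
Conditions: the appropriate enantiomer of TRIP (10 mol %), 12 (2 equiv), 5 Å molecular sieves, toluene, 0 °C to rt
Reagents that add atoms: none
Why: Proposed new method: the acid ionises either epimer of 15 with loss of water to the ortho-quinone methide 16, held hydrogen-bonded or ion-paired to the chiral phosphate, and the acyloxy-bearing alkene carbon of 12 attacks the methide carbon C4 because the 3,4-bis(benzyloxy)phenyl group carries the positive charge building up on the other alkene carbon, onto which O1 then closes. The closest known reaction type is the chiral-phosphoric-acid-catalysed inverse-demand hetero-Diels–Alder reaction of in situ ortho-quinone methides with styrenes, enamides or enol ethers; an enol ester as the two-carbon partner is the extension. Ring C closes as a six-membered ring in an intermolecular, asynchronous [4+2] mode (C3–C4 ahead of O1–C2), driven by rearomatisation of ring A. C2 and C3 are set cis by suprafacial transfer of the Z geometry of 12; C4 is set trans to C3 because the peri 5-benzyloxy group turns the C4 aryl group towards the carbonyl oxygen (Z methide) while the aryl and galloyloxy groups of 12 lie endo, which also leaves the C4 aryl group pseudo-axial and clear of that peri group; the absolute sense comes from the catalyst, whose 3,3′-aryl groups should leave open only the face of 16 that becomes the α face of ring C. The step needs regio-, endo- and face selectivity and must outrun Friedel–Crafts self-alkylation: the donor aryl group of 12 fixes the regiochemistry, the peri group and the phosphate pocket address the other two, and the C8 bromine blocks the most nucleophilic ring position of both 15 and 17, while attack by a remaining C6–H site would have to build a triarylmethane with six ortho substituents. Molecular sieves take up the water so that 12 is not hydrolysed, and the acid is too weak to protonate 12 and scramble its geometry.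

**Step 12**
Reactants: 17 bromo dimer
Product: 18 benzyl-protected epicatechin 3-O-gallate-(4β→8)-3-O-TBS-epicatechin (C8–H in the middle unit)
Conditions: Bu3SnH (5 equiv), AIBN (cat.), toluene, 85 °C
Reagents that add atoms: none
Why: Radical-chain hydrodebromination with tin hydride tolerates ester, silyl ether and benzyl ethers, and a high hydride concentration should reduce the aryl radical before it can cyclise onto a neighbouring benzyl group.

**Step 13**
Reactants: 18 debrominated dimer
Product: 19 dimer with free 3-OH in the bottom unit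
Conditions: HF·pyridine, pyridine, THF, 0 °C to rt
Reagents that add atoms: none
Why: Fluoride-mediated desilylation in a pyridine-buffered medium cleaves the secondary TBS ether without touching the gallate ester or the benzylated interflavan bond.

**Step 14**
Reactants: 19 dimer alcohol; 11 3,4,5-tris(benzyloxy)benzoic acid
Product: 20 benzyl-protected epicatechin 3-O-gallate-(4β→8)-epicatechin 3-O-gallate
Conditions: DCC, DMAP, CH2Cl2, rt
Reagents that add atoms: none
Why: Steglich esterification acylates the single free, axial C3 hydroxyl with retention because the C–O bond is not touched.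

**Step 15**
Reactants: 3 8-bromo-5,7,3′,4′-tetra-O-benzylepicatechin
Product: 21 8-bromo-4β-(2-ethoxyethoxy)-5,7,3′,4′-tetra-O-benzylepicatechin
Conditions: DDQ, 2-ethoxyethanol, CH2Cl2, rt
Reagents that add atoms: 2-ethoxyethanol, CCOCCO
Why: DDQ-mediated benzylic C–H oxidation abstracts hydride from C4, whose cation is stabilised by O1 and the 5- and 7-benzyloxy groups, and the alcohol adds to the β face, trans to the axial 3-hydroxyl, at a centre that is ionised again in step 17.

**Step 16**
Reactants: 21 4β-(2-ethoxyethoxy) bromide; 11 3,4,5-tris(benzyloxy)benzoic acid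
Product: 22 8-bromo-4β-(2-ethoxyethoxy)-5,7,3′,4′-tetra-O-benzylepicatechin 3-O-[3,4,5-tris(benzyloxy)benzoate]
Conditions: DCC, DMAP, CH2Cl2, rt
Reagents that add atoms: none
Why: Steglich esterification works under basic, non-ionising conditions, so the acid-labile C4 ether is kept while the C3 hydroxyl is galloylated.

**Step 17**
Reactants: 20 dimer digallate; 22 bromine-capped C4 electrophile
Product: 23 fully benzylated trimer trigallate with bromine at C8 of the top unit
Conditions: TMSOTf (0.2 equiv), 22 (1.1 equiv), CH2Cl2, −78 to −40 °C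
Reagents that add atoms: none
Why: This Lewis-acid-promoted Friedel–Crafts flavan coupling ionises the C4 ether of 22, C8 of the upper unit of the dimer is the known nucleophilic site, the bromine cap keeps 22 from condensing with itself, and the new C4 centre is set β because the 3-galloyloxy group shields the α face through its carbonyl oxygen.

**Step 18**
Reactants: 23 protected bromo trimer
Product: 24 procyanidin C1 3,3′,3″-tri-O-gallate
Conditions: H2 (1 atm), Pd(OH)2 on carbon, NaOAc (1.2 equiv), THF/MeOH/H2O, rt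
Reagents that add atoms: none
Why: Catalytic hydrogenolysis removes all twenty-one benzyl ethers and the aryl bromide in one operation without affecting esters, ring C ethers or stereocentres, and the acetate buffers the hydrogen bromide that could otherwise cleave interflavan bonds.

**Compound list**

1 | (−)-epicatechin (2R,3R) | Oc1cc(O)c2c(c1)O[C@H](c1ccc(O)c(O)c1)[C@H](O)C2 | starting material

2 | 5,7,3′,4′-tetra-O-benzyl-(−)-epicatechin | c1(OCc9ccccc9)cc(OCc9ccccc9)c2c(c1)O[C@H](c1ccc(OCc9ccccc9)c(OCc9ccccc9)c1)[C@H](O)C2 | intermediate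

3 | 8-bromo-5,7,3′,4′-tetra-O-benzylepicatechin | Brc2c(OCc9ccccc9)cc(OCc9ccccc9)c3c2O[C@H](c2ccc(OCc9ccccc9)c(OCc9ccccc9)c2)[C@H](O)C3 | intermediate

4 | 8-bromo-3-O-TBS-5,7,3′,4′-tetra-O-benzylepicatechin | Brc2c(OCc9ccccc9)cc(OCc9ccccc9)c3c2O[C@H](c2ccc(OCc9ccccc9)c(OCc9ccccc9)c2)[C@H](O[Si](C)(C)C(C)(C)C)C3 | intermediate

5 | 2,4,6-trihydroxybenzaldehyde | O=Cc1c(O)cc(O)cc1O | starting material

6 | 2,4-bis(benzyloxy)-6-hydroxybenzaldehyde | O=Cc1c(O)cc(OCc9ccccc9)cc1OCc9ccccc9 | intermediate

7 | 4,6-bis(benzyloxy)-3-bromo-2-hydroxybenzaldehyde | O=Cc1c(O)c(Br)c(OCc9ccccc9)cc1OCc9ccccc9 | intermediate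

8 | 2-(allyloxy)-4,6-bis(benzyloxy)-3-bromobenzaldehyde | O=Cc1c(OCC=C)c(Br)c(OCc9ccccc9)cc1OCc9ccccc9 | intermediate

9 | 3,4-bis(benzyloxy)benzaldehyde | O=Cc1ccc(OCc2ccccc2)c(OCc2ccccc2)c1 | starting material

10 | 1,2-bis(benzyloxy)-4-ethynylbenzene | C#Cc1ccc(OCc9ccccc9)c(OCc9ccccc9)c1 | intermediate

11 | 3,4,5-tris(benzyloxy)benzoic acid | OC(=O)c1cc(OCc9ccccc9)c(OCc9ccccc9)c(OCc9ccccc9)c1 | starting material

12 | (Z)-2-[3,4-bis(benzyloxy)phenyl]vinyl 3,4,5-tris(benzyloxy)benzoate | O=C(O/C=C\c1ccc(OCc9ccccc9)c(OCc9ccccc9)c1)c1cc(OCc9ccccc9)c(OCc9ccccc9)c(OCc9ccccc9)c1 | intermediate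

13 | 8-lithio-3-O-TBS-5,7,3′,4′-tetra-O-benzylepicatechin | [Li]c2c(OCc9ccccc9)cc(OCc9ccccc9)c3c2O[C@H](c2ccc(OCc9ccccc9)c(OCc9ccccc9)c2)[C@H](O[Si](C)(C)C(C)(C)C)C3 | intermediate

14 | allyl-protected diarylcarbinol (epimer mixture, one epimer drawn) | C=CCOc1c(Br)c(OCc9ccccc9)cc(OCc9ccccc9)c1[C@@H](O)c2c(OCc9ccccc9)cc(OCc9ccccc9)c3c2O[C@H](c2ccc(OCc9ccccc9)c(OCc9ccccc9)c2)[C@H](O[Si](C)(C)C(C)(C)C)C3 | intermediate

15 | ortho-hydroxy diarylcarbinol (epimer mixture, one epimer drawn) | Oc1c(Br)c(OCc9ccccc9)cc(OCc9ccccc9)c1[C@@H](O)c2c(OCc9ccccc9)cc(OCc9ccccc9)c3c2O[C@H](c2ccc(OCc9ccccc9)c(OCc9ccccc9)c2)[C@H](O[Si](C)(C)C(C)(C)C)C3 | intermediate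

16 | ortho-quinone methide of ring A, Z at the methide bond (aryl group on the carbonyl side) | O=C1C(Br)=C(OCc9ccccc9)C=C(OCc9ccccc9)/C1=C/c2c(OCc9ccccc9)cc(OCc9ccccc9)c3c2O[C@H](c2ccc(OCc9ccccc9)c(OCc9ccccc9)c2)[C@H](O[Si](C)(C)C(C)(C)C)C3 | intermediate

17 | benzyl-protected 8-bromoepicatechin 3-O-gallate-(4β→8)-3-O-TBS-epicatechin | O=C(O[C@@H]1[C@@H](c2c(OCc9ccccc9)cc(OCc9ccccc9)c3c2O[C@H](c2ccc(OCc9ccccc9)c(OCc9ccccc9)c2)[C@H](O[Si](C)(C)C(C)(C)C)C3)c2c(OCc9ccccc9)cc(OCc9ccccc9)c(Br)c2O[C@@H]1c1ccc(OCc9ccccc9)c(OCc9ccccc9)c1)c1cc(OCc9ccccc9)c(OCc9ccccc9)c(OCc9ccccc9)c1 | intermediate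

18 | debrominated dimer (middle 3-O-gallate, bottom 3-O-TBS) | O=C(O[C@@H]1[C@@H](c2c(OCc9ccccc9)cc(OCc9ccccc9)c3c2O[C@H](c2ccc(OCc9ccccc9)c(OCc9ccccc9)c2)[C@H](O[Si](C)(C)C(C)(C)C)C3)c2c(OCc9ccccc9)cc(OCc9ccccc9)cc2O[C@@H]1c1ccc(OCc9ccccc9)c(OCc9ccccc9)c1)c1cc(OCc9ccccc9)c(OCc9ccccc9)c(OCc9ccccc9)c1 | intermediate

19 | dimer with free bottom 3-OH | O=C(O[C@@H]1[C@@H](c2c(OCc9ccccc9)cc(OCc9ccccc9)c3c2O[C@H](c2ccc(OCc9ccccc9)c(OCc9ccccc9)c2)[C@H](O)C3)c2c(OCc9ccccc9)cc(OCc9ccccc9)cc2O[C@@H]1c1ccc(OCc9ccccc9)c(OCc9ccccc9)c1)c1cc(OCc9ccccc9)c(OCc9ccccc9)c(OCc9ccccc9)c1 | intermediate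

20 | benzyl-protected dimer 3,3′-digallate | O=C(O[C@@H]1[C@@H](c2c(OCc9ccccc9)cc(OCc9ccccc9)c3c2O[C@H](c2ccc(OCc9ccccc9)c(OCc9ccccc9)c2)[C@H](OC(=O)c2cc(OCc9ccccc9)c(OCc9ccccc9)c(OCc9ccccc9)c2)C3)c2c(OCc9ccccc9)cc(OCc9ccccc9)cc2O[C@@H]1c1ccc(OCc9ccccc9)c(OCc9ccccc9)c1)c1cc(OCc9ccccc9)c(OCc9ccccc9)c(OCc9ccccc9)c1 | intermediate

21 | 8-bromo-4β-(2-ethoxyethoxy)-5,7,3′,4′-tetra-O-benzylepicatechin | CCOCCO[C@H]3c4c(OCc9ccccc9)cc(OCc9ccccc9)c(Br)c4O[C@H](c4ccc(OCc9ccccc9)c(OCc9ccccc9)c4)[C@@H]3O | intermediate

22 | 3-O-[3,4,5-tris(benzyloxy)benzoate] of 21 | CCOCCO[C@H]3c4c(OCc9ccccc9)cc(OCc9ccccc9)c(Br)c4O[C@H](c4ccc(OCc9ccccc9)c(OCc9ccccc9)c4)[C@@H]3OC(=O)c3cc(OCc9ccccc9)c(OCc9ccccc9)c(OCc9ccccc9)c3 | intermediate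

23 | fully benzylated trimer trigallate, bromine at C8 of the top unit | O=C(O[C@@H]1[C@@H](c2c(OCc9ccccc9)cc(OCc9ccccc9)c3c2O[C@H](c2ccc(OCc9ccccc9)c(OCc9ccccc9)c2)[C@H](OC(=O)c2cc(OCc9ccccc9)c(OCc9ccccc9)c(OCc9ccccc9)c2)C3)c2c(OCc9ccccc9)cc(OCc9ccccc9)c([C@H]3c4c(OCc9ccccc9)cc(OCc9ccccc9)c(Br)c4O[C@H](c4ccc(OCc9ccccc9)c(OCc9ccccc9)c4)[C@@H]3OC(=O)c3cc(OCc9ccccc9)c(OCc9ccccc9)c(OCc9ccccc9)c3)c2O[C@@H]1c1ccc(OCc9ccccc9)c(OCc9ccccc9)c1)c1cc(OCc9ccccc9)c(OCc9ccccc9)c(OCc9ccccc9)c1 | intermediate

24 | procyanidin C1 3,3′,3″-tri-O-gallate | O=C(O[C@@H]1[C@@H](c2c(O)cc(O)c3c2O[C@H](c2ccc(O)c(O)c2)[C@H](OC(=O)c2cc(O)c(O)c(O)c2)C3)c2c(O)cc(O)c([C@H]3c4c(O)cc(O)cc4O[C@H](c4ccc(O)c(O)c4)[C@@H]3OC(=O)c3cc(O)c(O)c(O)c3)c2O[C@@H]1c1ccc(O)c(O)c1)c1cc(O)c(O)c(O)c1 | target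

**Step count**

Total step count: 18. Longest linear sequence: 11 steps (1, 2, 3, 9, 10, 11, 12, 13, 14, 17, 18).

**Steps most likely to fail**

Step 11 (bears the label "Proposed new method:").
- The weakly nucleophilic enol ester may be too slow to capture the strongly stabilised methide.
- A stepwise course may erode the cis and trans relationships or the facial selectivity.
- The fallback is the known cationic flavan coupling, which sets out from 2 and 22 and comes back at 17.
- Compound 2 is silylated (TBSCl, imidazole, DMF) to 3-O-TBS-5,7,3′,4′-tetra-O-benzylepicatechin F1.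
- The free C8 of F1 is then joined to the bromine-capped electrophile 22 with catalytic TMSOTf in CH2Cl2 at −78 °C. The 3-galloyloxy group directs attack to the β face, so 17 should result.

Step 17.
- The large dimer may react sluggishly, or attack may occur through a C6 position.
- Acid-induced scrambling of the existing interflavan bond is also possible.
- The fallback changes the class of electrophile and the mode of activation. It sets out from 22 and comes back at 23.
- Compound 22 is treated with 2-mercaptobenzothiazole and catalytic BF3·OEt2 (CH2Cl2, −78 to 0 °C). This gives the 4β-(benzothiazol-2-ylthio) analogue of 22, F2.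
- F2 is activated by the thiophilic salt AgBF4 in THF at 0 °C in the presence of 20. The coupling then runs without an oxophilic Lewis acid.

Step 5.
- Bromination may take place between the two benzyloxy groups, or twice, which would misplace the cap.
- The fallback reverses the order of events. It sets out from 5 and comes back at 7.
- Compound 5, whose two free ring positions are equivalent, is monobrominated (NBS, MeCN, 0 °C) to 3-bromo-2,4,6-trihydroxybenzaldehyde F3.
- Two equivalents of BnBr with K2CO3 in DMF should then alkylate O4 and the less hindered O6. The hydroxyl wedged between bromine and the formyl group stays free.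

**Further compounds**

F1 | step 11 | 3-O-TBS-5,7,3′,4′-tetra-O-benzylepicatechin | c1(OCc9ccccc9)cc(OCc9ccccc9)c2c(c1)O[C@H](c1ccc(OCc9ccccc9)c(OCc9ccccc9)c1)[C@H](O[Si](C)(C)C(C)(C)C)C2
F2 | step 17 | 8-bromo-4β-(benzothiazol-2-ylthio)-5,7,3′,4′-tetra-O-benzylepicatechin 3-O-[3,4,5-tris(benzyloxy)benzoate] | c5(nc6ccccc6s5)S[C@H]3c4c(OCc9ccccc9)cc(OCc9ccccc9)c(Br)c4O[C@H](c4ccc(OCc9ccccc9)c(OCc9ccccc9)c4)[C@@H]3OC(=O)c3cc(OCc9ccccc9)c(OCc9ccccc9)c(OCc9ccccc9)c3
F3 | step 5 | 3-bromo-2,4,6-trihydroxybenzaldehyde | O=Cc1c(O)c(Br)c(O)cc1O
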